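**Retrosynthetic overview**
1. Ester C–O bond last: target ⇒ (2R)-chromen-2-ylmethanol (C7 oxygen as MOM ether) + MOM-protected (E)-ferulic acid.
2. Pyran ring ⇒ contraction of a seven-membered 2,3-dihydro-1-benzoxepin-3-ol by an O-to-O aryl shift (Smiles type). O1 and the ester oxygen sit on neighbouring carbons (C2 and its CH2, a 1,2-diol pair), and the C6 acetyl group is para to C8a, the arene carbon that carries O1; C8a can therefore take up the tertiary alkoxide at its ipso position and release the CH2 oxygen.
3. Oxepine ring ⇒ ring-closing metathesis of an aryl ether diene ⇒ 5-vinyl-2,4-dihydroxyacetophenone + monotosylate of (2R)-2-methylbut-3-ene-1,2-diol.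
4. Stereocentre ⇒ Pd-catalysed dynamic kinetic asymmetric opening of racemic isoprene monoxide; arene ⇒ 2,4-dihydroxyacetophenone (C5 iodination, vinylation).
5. Ring order: benzene ring bought; oxepine ring by metathesis; pyran ring from the oxepine ring by loss of one ring atom.

Key step: step 8

Remark: the descriptor at C2 of the target works out as (R) (O1 > CH2O > C3 > CH3); the site of iodination in step 1 and the sense of induction in step 3 are predictions from close analogies and are to be confirmed on the first intermediates.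

**Step 1**
Reactants: 1 1-(2,4-dihydroxyphenyl)ethanone
Product: 2 1-(2,4-dihydroxy-5-iodophenyl)ethanone
Conditions: ICl (1.05 equiv), AcOH, 20 °C
Reagents that add atoms: iodine monochloride, ClI
Why: Electrophilic aromatic iodination should go to C5, which is para to the 2-hydroxyl, ortho to the 4-hydroxyl and less hindered than C3 between the two oxygens.

**Step 2**
Reactants: 2 1-(2,4-dihydroxy-5-iodophenyl)ethanone
Product: 3 1-(5-ethenyl-2,4-dihydroxyphenyl)ethanone
Conditions: vinylboronic acid pinacol ester (1.3 equiv), Pd(dppf)Cl2 (3 mol %), K2CO3 (3 equiv), dioxane/H2O (4:1), 80 °C, BHT (trace)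
Reagents that add atoms: 2-ethenyl-4,4,5,5-tetramethyl-1,3,2-dioxaborolane, C=CB1OC(C)(C)C(C)(C)O1
Why: Suzuki–Miyaura coupling of an aryl iodide tolerates free phenols, and it is run before the side chain is attached so that no pendant alkene can trap the arylpalladium species in a Heck cyclisation.

**Step 3**
Reactants: 4 rac-2-ethenyl-2-methyloxirane (isoprene monoxide)
Product: 6 (2R)-2-methylbut-3-ene-1,2-diol, via sodium carbonate monoester 5 (not isolated)
Conditions: Pd2(dba)3·CHCl3 (1 mol %), DACH-phenyl Trost ligand (3 mol %; the antipode that leads to the (R)-diol, (S,S) expected by analogy, to be confirmed by optical rotation), NaHCO3, Et3B (1 mol %), CH2Cl2/H2O, 20 °C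
Reagents that add atoms: sodium hydrogen carbonate, [Na+].OC([O-])=O
Why: Tsuji–Trost-type dynamic kinetic asymmetric substitution: both enantiomers of 4 ionise to interconverting π-allylpalladium alkoxides, the boron-bound alkoxide delivers hydrogen carbonate to the more substituted allyl terminus inside the chiral pocket (this sets the tertiary carbinol centre), and water then hydrolyses the carbonate monoester.

**Step 4**
Reactants: 6 (2R)-2-methylbut-3-ene-1,2-diol
Product: 7 (2R)-2-hydroxy-2-methylbut-3-en-1-yl 4-methylbenzenesulfonate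
Conditions: TsCl (1.05 equiv), Et3N, Bu2SnO (2 mol %), CH2Cl2, 0 °C
Reagents that add atoms: 4-methylbenzenesulfonyl chloride, Cc1ccc(cc1)S(Cl)(=O)=O
Why: Tin-catalysed sulfonylation of a 1,2-diol is selective for the primary hydroxyl, and the tertiary allylic hydroxyl and its stereocentre are not touched.

**Step 5**
Reactants: 3 1-(5-ethenyl-2,4-dihydroxyphenyl)ethanone; 7 (2R)-2-hydroxy-2-methylbut-3-en-1-yl 4-methylbenzenesulfonate
Product: 9 1-{5-ethenyl-2-hydroxy-4-[(2R)-2-hydroxy-2-methylbut-3-en-1-yl]oxyphenyl}ethanone, via (2R)-2-ethenyl-2-methyloxirane 8 (not isolated)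
Conditions: K2CO3 (2.5 equiv), DMF, 65 °C, BHT (trace)
Reagents that add atoms: none
Why: Williamson-type etherification through the epoxide: base closes 7 to the vinyl epoxide 8 without breaking the C–O bond at the stereocentre, and the more acidic, non-chelated 4-phenoxide opens 8 at the unhindered CH2 (SN2), so the (R) centre is carried over unchanged.

**Step 6**
Reactants: 9 1-{5-ethenyl-2-hydroxy-4-[(2R)-2-hydroxy-2-methylbut-3-en-1-yl]oxyphenyl}ethanone
Product: 10 1-{5-ethenyl-4-[(2R)-2-hydroxy-2-methylbut-3-en-1-yl]oxy-2-(methoxymethoxy)phenyl}ethanone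
Conditions: MOMCl (1.5 equiv), K2CO3 (3 equiv), acetone, 45 °C
Reagents that add atoms: chloromethyl methyl ether, COCCl
Why: The chelated phenol is alkylated as its phenoxide, whereas K2CO3 does not deprotonate the tertiary alcohol, so only the phenol is capped.

**Step 7**
Reactants: 10 1-{5-ethenyl-4-[(2R)-2-hydroxy-2-methylbut-3-en-1-yl]oxy-2-(methoxymethoxy)phenyl}ethanone
Product: 11 1-[(3R)-3-hydroxy-8-(methoxymethoxy)-3-methyl-2,3-dihydro-1-benzoxepin-7-yl]ethanone
Conditions: second-generation Grubbs catalyst RuCl2(PCy3)(H2IMes)(=CHPh) (5 mol %), CH2Cl2 (5 mM), 40 °C; filtration through Et3N-washed silica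
Reagents that add atoms: none
Why: Ring-closing metathesis of two monosubstituted alkenes held close by the quaternary carbinol carbon closes the seven-membered ring with the cis alkene that the ring enforces, and a tertiary allylic alcohol cannot isomerise to a ketone.

**Step 8**
Reactants: 11 1-[(3R)-3-hydroxy-8-(methoxymethoxy)-3-methyl-2,3-dihydro-1-benzoxepin-7-yl]ethanone
Product: 13 1-[(2R)-2-(hydroxymethyl)-7-(methoxymethoxy)-2-methyl-2H-chromen-6-yl]ethanone, via bicyclic Meisenheimer adduct 12 (not isolated)
Conditions: KOt-Bu (0.3 equiv), THF/t-BuOH (4:1), 20 to 45 °C, dark; aq. NH4Cl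
Reagents that add atoms: none
Why: Proposed new method: the tertiary alkoxide of 11, formed reversibly by catalytic base, adds to the ipso carbon C9a (para to the C7 acetyl group) to give adduct 12, a levoglucosenone-like 6,8-dioxabicyclo[3.2.1]oct-2-ene ketal whose charge rests on the acetyl oxygen; 12 then expels the CH2 oxygen O1, so the aryl group has moved from the primary to the tertiary oxygen and the seven-membered ring has become the 2H-pyran ring. The closest known reaction type is the Smiles rearrangement, the O-to-O aryl migration of 2-aryloxy alkoxides through a spiro-dioxolane Meisenheimer complex, which has not been shown inside a benzoxepine or with an acetyl group as the only activator. The pyran ring closes by 6-exo-trig addition of oxygen to the arene carbon (5-exo-trig with respect to the O–C–C–O unit), both favoured modes. No stereocentre is created: no bond to the carbinol carbon is broken, so its (R) configuration becomes that of C2 of the chromene, and the transient sp3 centre at C9a is flattened again. The step needs attack at C9a only and forward collapse of 12: the para acetyl group and the MOM-capped, non-ionisable neighbouring oxygen make C9a the one electrophilic ring carbon, release of the seven-membered ring and formation of the less basic primary alkoxide pull the equilibrium to 13, and catalytic base in t-BuOH keeps most of the acetyl group un-enolised.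

**Step 9**
Reactants: 14 (E)-ferulic acid
Product: 16 (2E)-3-[3-methoxy-4-(methoxymethoxy)phenyl]prop-2-enoic acid, via bis-MOM ferulate 15 (not isolated)
Conditions: MOMCl (2.5 equiv), i-Pr2NEt (3 equiv), CH2Cl2, 0 to 20 °C; then LiOH (3 equiv), THF/MeOH/H2O, 20 °C; cold dilute HCl to pH 4
Reagents that add atoms: chloromethyl methyl ether, COCCl; lithium hydroxide, [Li+].[OH-]
Why: Exhaustive O-alkylation followed by saponification cleaves only the acyl acetal (the MOM ester) and leaves the aryl MOM ether and the (E)-alkene intact.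

**Step 10**
Reactants: 13 1-[(2R)-2-(hydroxymethyl)-7-(methoxymethoxy)-2-methyl-2H-chromen-6-yl]ethanone; 16 (2E)-3-[3-methoxy-4-(methoxymethoxy)phenyl]prop-2-enoic acid
Product: 17 [(2R)-6-acetyl-7-(methoxymethoxy)-2-methyl-2H-chromen-2-yl]methyl (2E)-3-[3-methoxy-4-(methoxymethoxy)phenyl]prop-2-enoate
Conditions: EDC·HCl (1.5 equiv), DMAP (0.3 equiv), CH2Cl2, 20 °C
Reagents that add atoms: none
Why: Steglich esterification acylates the primary alcohol through the acylpyridinium ion under neutral conditions that leave the chromene, the ketone and both MOM ethers untouched.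

**Step 11**
Reactants: 17 [(2R)-6-acetyl-7-(methoxymethoxy)-2-methyl-2H-chromen-2-yl]methyl (2E)-3-[3-methoxy-4-(methoxymethoxy)phenyl]prop-2-enoate
Product: 18 [(2R)-6-acetyl-7-hydroxy-2-methyl-2H-chromen-2-yl]methyl (2E)-3-(4-hydroxy-3-methoxyphenyl)prop-2-enoate (CNP0375196.1)
Conditions: 3 M aq. HCl, THF/i-PrOH, 45 °C, dark
Reagents that add atoms: none
Why: Acid hydrolysis of the two aryl methoxymethyl acetals should free both phenols, while the acyloxymethyl group at C2 disfavours ionisation of the C2–O1 bond and the hindered alcohol solvent suppresses transesterification, so the ester and the stereocentre should persist.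

**Compound list**
1 | 1-(2,4-dihydroxyphenyl)ethanone | CC(=O)c1ccc(O)cc1O | starting material
2 | 1-(2,4-dihydroxy-5-iodophenyl)ethanone | CC(=O)c1cc(I)c(O)cc1O | intermediate
3 | 1-(5-ethenyl-2,4-dihydroxyphenyl)ethanone | CC(=O)c1cc(C=C)c(O)cc1O | intermediate
4 | rac-2-ethenyl-2-methyloxirane (isoprene monoxide) | C=CC1(C)CO1 | starting material
5 | sodium (2R)-1-hydroxy-2-methylbut-3-en-2-yl carbonate | OC[C@@](OC(=O)[O-])(C)C=C.[Na+] | intermediate
6 | (2R)-2-methylbut-3-ene-1,2-diol | OC[C@@](O)(C)C=C | intermediate
7 | (2R)-2-hydroxy-2-methylbut-3-en-1-yl 4-methylbenzenesulfonate | Cc1ccc(cc1)S(=O)(=O)OC[C@@](O)(C)C=C | intermediate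
8 | (2R)-2-ethenyl-2-methyloxirane | C=C[C@]1(C)CO1 | intermediate
9 | 1-{5-ethenyl-2-hydroxy-4-[(2R)-2-hydroxy-2-methylbut-3-en-1-yl]oxyphenyl}ethanone | CC(=O)c1cc(C=C)c(OC[C@@](O)(C)C=C)cc1O | intermediate
10 | 1-{5-ethenyl-4-[(2R)-2-hydroxy-2-methylbut-3-en-1-yl]oxy-2-(methoxymethoxy)phenyl}ethanone | CC(=O)c1cc(C=C)c(OC[C@@](O)(C)C=C)cc1OCOC | intermediate
11 | 1-[(3R)-3-hydroxy-8-(methoxymethoxy)-3-methyl-2,3-dihydro-1-benzoxepin-7-yl]ethanone | CC(=O)c1cc2C=C[C@@](C)(O)COc2cc1OCOC | intermediate
12 | potassium salt of the bicyclic Meisenheimer adduct (tertiary oxygen bonded to the ipso carbon C9a; 6,8-dioxabicyclo[3.2.1]oct-2-ene ketal fused to the cyclohexadienide, charge on the acetyl oxygen) | CC([O-])=C1C=C2C=C[C@]3(C)CO[C@]2(O3)C=C1OCOC.[K+] | intermediate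
13 | 1-[(2R)-2-(hydroxymethyl)-7-(methoxymethoxy)-2-methyl-2H-chromen-6-yl]ethanone | OC[C@@]1(C)C=Cc2cc(C(C)=O)c(OCOC)cc2O1 | intermediate
14 | (E)-ferulic acid | COc1cc(/C=C/C(O)=O)ccc1O | starting material
15 | methoxymethyl (2E)-3-[3-methoxy-4-(methoxymethoxy)phenyl]prop-2-enoate | COCOC(=O)/C=C/c1ccc(OCOC)c(OC)c1 | intermediate
16 | (2E)-3-[3-methoxy-4-(methoxymethoxy)phenyl]prop-2-enoic acid | COCOc1ccc(/C=C/C(O)=O)cc1OC | intermediate
17 | [(2R)-6-acetyl-7-(methoxymethoxy)-2-methyl-2H-chromen-2-yl]methyl (2E)-3-[3-methoxy-4-(methoxymethoxy)phenyl]prop-2-enoate | COc1cc(/C=C/C(=O)OC[C@@]2(C)C=Cc3cc(C(C)=O)c(OCOC)cc3O2)ccc1OCOC | intermediate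
18 | [(2R)-6-acetyl-7-hydroxy-2-methyl-2H-chromen-2-yl]methyl (2E)-3-(4-hydroxy-3-methoxyphenyl)prop-2-enoate | COc1cc(/C=C/C(=O)OC[C@@]2(C)C=Cc3cc(C(C)=O)c(O)cc3O2)ccc1O | target

Total step count: 11. Longest linear sequence: 8 steps (steps 1, 2, 5, 6, 7, 8, 10, 11 from compound 1; equally steps 3, 4, 5, 6, 7, 8, 10, 11 from compound 4).

**Steps most likely to fail**

Step 8 (Proposed new method). Deprotonation at the acetyl methyl group instead of the tertiary hydroxyl may drain the alkoxide and lower the electrophilicity of the ring, so that ipso addition stalls. Alternatively the alkoxide may expel the aryloxide at CH2 (epoxide formation) and the material may degrade. The fallback uses known chemistry, sets out from compound 3 (with compound 4) and comes back to the route at compound 13. Palladium-catalysed asymmetric allylic etherification of the acidic 4-hydroxyl of 3 with racemic 4 (Pd2(dba)3·CHCl3, the same Trost ligand antipode as in step 3, CH2Cl2) adds the phenol oxygen to the more substituted allyl terminus. This should give the tertiary aryl ether 1-{5-ethenyl-2-hydroxy-4-[(2R)-1-hydroxy-2-methylbut-3-en-2-yl]oxyphenyl}ethanone F1. Capping of the chelated phenol with MOMCl/K2CO3 in acetone should give 1-{5-ethenyl-4-[(2R)-1-hydroxy-2-methylbut-3-en-2-yl]oxy-2-(methoxymethoxy)phenyl}ethanone F2. Ring-closing metathesis with the second-generation Grubbs catalyst then closes the six-membered ring directly to 13.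

Step 5. The phenoxide may add to the vinyl terminus of the vinyl epoxide formed in the flask (conjugate opening) instead of the CH2, or the hydroxystyrene may polymerise in hot basic DMF. The fallback sets out from compound 3 and comes back at compound 9; it takes the stereocentre from commercial (2S)-2-methylglycidol and so also replaces steps 3 and 4. Mitsunobu etherification of the 4-hydroxyl of 3 with (2S)-2-methylglycidol (PPh3, DIAD, THF, 0 °C) should give the glycidyl ether 1-{5-ethenyl-2-hydroxy-4-[(2R)-2-methyloxiran-2-yl]methoxyphenyl}ethanone F3. One-carbon homologation of the epoxide with dimethylsulfonium methylide (Me3S+ I−, n-BuLi, THF, −10 to 20 °C, excess) then opens it at CH2 and eliminates dimethyl sulfide to give the tertiary allylic alcohol 9; the phenoxide formed in the flask shields the acetyl group.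

Step 11. Protonation of the styrenic double bond of the chromene (oligomerisation) or acid-catalysed cleavage or exchange of the ferulate ester may outrun hydrolysis of the less labile guaiacol MOM ether. The fallback sets out from compound 13 and comes back at compound 18; it builds the ferulate with its phenol free, so that only the very labile MOM ether next to the acetyl group remains to be removed. Heating 13 with Meldrum's acid (toluene, 90 °C) should give the malonic half-ester 3-{[(2R)-6-acetyl-7-(methoxymethoxy)-2-methyl-2H-chromen-2-yl]methoxy}-3-oxopropanoic acid F4. Knoevenagel–Doebner condensation with vanillin (pyridine, piperidine cat., 70 °C) with loss of CO2 should give [(2R)-6-acetyl-7-(methoxymethoxy)-2-methyl-2H-chromen-2-yl]methyl (2E)-3-(4-hydroxy-3-methoxyphenyl)prop-2-enoate F5. Brief treatment with PPTS in i-PrOH (55 °C) then frees the chelated phenol to give 18.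

**Further compounds**
F1 | step 8 | 1-{5-ethenyl-2-hydroxy-4-[(2R)-1-hydroxy-2-methylbut-3-en-2-yl]oxyphenyl}ethanone | CC(=O)c1cc(C=C)c(O[C@@](C)(CO)C=C)cc1O
F2 | step 8 | 1-{5-ethenyl-4-[(2R)-1-hydroxy-2-methylbut-3-en-2-yl]oxy-2-(methoxymethoxy)phenyl}ethanone | CC(=O)c1cc(C=C)c(O[C@@](C)(CO)C=C)cc1OCOC
F3 | step 5 | 1-{5-ethenyl-2-hydroxy-4-[(2R)-2-methyloxiran-2-yl]methoxyphenyl}ethanone | CC(=O)c1cc(C=C)c(OC[C@@]2(C)CO2)cc1O
F4 | step 11 | 3-{[(2R)-6-acetyl-7-(methoxymethoxy)-2-methyl-2H-chromen-2-yl]methoxy}-3-oxopropanoic acid | OC(=O)CC(=O)OC[C@@]1(C)C=Cc2cc(C(C)=O)c(OCOC)cc2O1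
F5 | step 11 | [(2R)-6-acetyl-7-(methoxymethoxy)-2-methyl-2H-chromen-2-yl]methyl (2E)-3-(4-hydroxy-3-methoxyphenyl)prop-2-enoate | COc1cc(/C=C/C(=O)OC[C@@]2(C)C=Cc3cc(C(C)=O)c(OCOC)cc3O2)ccc1O
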